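(The earlier runs and the new flask are calculated on assumed constants; noise was put on by code.)

Slowness is what I look for in this flask: the asked time, 120 min, lies well past its last reading at 40.0 min, so I need the slow part of the curve.

common to all: starting material 0.014 M

| run | reagent in the second phase | protic impurity | remark | time | volume of the second phase over the first |
|---|---|---|---|---|---|
| Monday's | 0.021 M | 0.014 M | the very flask that is asked about, followed so far |  |  |
| Wednesday's | 0.021 M | 0.0070 M | run made earlier |  |  |
| flask | 0.0210 M | 0.0140 M |  | 2.0 h | 0.50 |

- Monday's (time / min: target / %, starting material / %): 2.50: 7.1, 89.0; 8.00: 34.7, 59.5; 12.0: 47.9, 41.2; 20.0: 62.5, 17.8; 30.0: 68.9, 5.0; 40.0: 66.5, 2.0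
- Wednesday's (time / min: target / %, starting material / %): 6.00: 26.3, 70.5; 15.0: 54.5, 34.9; 30.0: 74.3, 6.4; 50.0: 65.0, 1.3; 60.0: 59.8, 0.6; 80.0: 49.1, 0

(scatter of a reading: 1 percentage point)

1. the target and product in the second phase together standing at 2.0 h, as a percentage of the starting material charged
2. part of the starting material charged that has reacted at 2.0 h

- amounts and yields of target count product in the second phase too
- in the second phase: reagent in the second phase, product in the second phase; everything else is in the first
- charges count per volume of the first phase; a concentration in a rate is the amount of a species over the volume of its own phase; every rate counts per litre of the first phase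
- the earlier runs hold the two phases in the same ratio of volumes as the flask asked about

The late fall is cleanest in Wednesday's run, where starting material is nearly gone at 1.3%. From 50.0 min to 60.0 min target and second-phase product together fall with a time constant of 120 min, and from 60.0 min to 80.0 min with 101 min. These agree within the scatter, but the readings span only a factor of 1.32, too little to fix an order, so first order in c(target) is my working assumption and not a finding. Over the whole stretch, the first-order tail time constant, the time in which the late total falls by a factor of e, reads 107 min.

Now I draw Monday's flask. Target first climbs at 0.0502 /min of the charge, while starting material falls with a time constant of 9.94 min, about ten times quicker than the tail. Counting lost starting material as inflow, inflow crosses the tail's loss near 30.2 min, and the readings peak at 68.9%. No reading shows a level, so I let the tail run. Assuming it holds despite twice Wednesday's impurity, my reckoning from 66.5% gives 31.5%, with >99.9% reacted.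

The forecast says 31% (26% to 37%) and 99.9% (97.5% to 100%), noting that “this decay looks independent of impurity”.

The flask gives 35.4%, with 100% reacted.

    target → over-reaction product (k = 0.0928 /h)
    reagent in the reaction phase ⇌ dormant form (K = 0.997, k = 0.0329 /h)
    target ⇌ product in the second phase, rate k3*([target] - [product in the second phase]/K3) per volume of the first phase (partition coefficient = 30.0, kL = 0.170 /h)
    starting material + protic impurity → quenched substrate (k = 37.6 /M/h)
    starting material + reagent in the reaction phase → target (k = 3260 /M/h)
    target → decomposed product (k = 0.550 /h)
    reagent in the reaction phase ⇌ reagent in the second phase, rate k7*([reagent in the reaction phase] - [reagent in the second phase]/K7) per volume of the first phase (partition coefficient = 0.468, kL = 0.623 /h)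

From 1.00 h to 2.00 h this flask's tail time constant is 129 min, longer than the 107 min read earlier. It stands at 35.4% in part because target decomposes while its crossing into the second phase drags: with fast crossing the flask holds 82.8%, and without decomposition 78.0%. On Wednesday's run, the tail carried from its last reading gives 33.8%, and that run stands at 37.5% at the asked time.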